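## Retrosynthetic overview

1. The target is opened in one operation to an acyclic (E,E)-dienone keto-phenol that holds all 28 carbons: retro-aldol condensation (cyclohexenone), retro-Michael between the two quaternary carbons (cyclopentane), retro-oxa-Michael (chroman).
2. Forward ring order, all in the last flask: chroman ring, then cyclopentane, then cyclohexenone; two organocatalysts used in relay set the three stereocentres there.
3. Dienone ⇒ E-alkenyl iodide (arene arm) + E-keto-enal (C15 arm) by Nozaki–Hiyama–Kishi coupling, then MnO2.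
4. Keto-enal ⇒ geranyl acetate (E-alkene bought): SeO2 oxidation of the terminal methyl, a C5 Grignard reagent from 4-chloro-2-methylbutan-2-ol, redox isomerisation, release of the enal.
5. Alkenyl iodide ⇒ 4-methoxy-2-methylphenol: ortho-formylation, propargylation/ionic hydrogenation, carboalumination–iodination.

The facial sense given by each of the two cinchona-derived catalysts in step 10 is not asserted; both are available in the quinidine and the quinine series, so for each the hand that delivers the required face is the one used.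

## Route

Step 1
Reactants: 1 geranyl acetate [(2E)-3,7-dimethylocta-2,6-dien-1-yl acetate]
Product: 3 (2E,6E)-3,7-dimethyl-8-oxoocta-2,6-dien-1-yl acetate, via allylic alcohol 2 (not isolated)
Conditions: SeO2 (0.5 equiv), t-BuOOH, salicylic acid (cat.), CH2Cl2, rt; then MnO2, CH2Cl2, rt
Reagents that add atoms: selenium dioxide, O=[Se]=O (delivers the oxygen atom and is regenerated); tert-butyl hydroperoxide, CC(C)(C)OO (stoichiometric oxygen source)
Why: Riley allylic oxidation attacks only the E-methyl group of the electron-rich terminal alkene because the 2,3-alkene is deactivated by its allylic acetate, and MnO2 then converges the alcohol/aldehyde mixture on the E-enal without creating a stereocentre.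

Step 2
Reactants: 3 (2E,6E)-3,7-dimethyl-8-oxoocta-2,6-dien-1-yl acetate; 4 4-chloro-2-methylbutan-2-ol
Product: 6 (2E,6E)-8,11-dihydroxy-3,7,11-trimethyldodeca-2,6-dien-1-yl acetate, via alkoxide Grignard reagent 5 (not isolated)
Conditions: 4, i-PrMgCl (1 equiv), THF, −20 °C, then Mg, reflux; added to 3, THF, −78 °C; aq. NH4Cl
Reagents that add atoms: none
Why: Grignard 1,2-addition of the Normant-type alkoxide-bearing reagent to the enal is far faster at −78 °C than attack on the acetate, so the five-carbon tertiary-alcohol arm is installed in one operation; the new carbinol centre is racemic and is erased in step 3.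

Step 3
Reactants: 6 (2E,6E)-8,11-dihydroxy-3,7,11-trimethyldodeca-2,6-dien-1-yl acetate
Product: 7 (2E)-11-hydroxy-3,7,11-trimethyl-8-oxododec-2-en-1-yl acetate
Conditions: [Ir(cod)(PCy3)(py)]PF6 (3 mol %), H2 (brief activation, then Ar purge), THF, rt
Reagents that add atoms: none
Why: Iridium-hydride-catalysed redox isomerisation of the secondary allylic alcohol (alkene insertion, β-hydride elimination to the enol, tautomerisation) gives the saturated α-methyl ketone, while the other alkene has no carbinol hydrogen and stays in place; the α-methyl centre is racemic and is later funnelled through an enamine.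

Step 4
Reactants: 7 (2E)-11-hydroxy-3,7,11-trimethyl-8-oxododec-2-en-1-yl acetate
Product: 9 (2E)-11-hydroxy-3,7,11-trimethyl-8-oxododec-2-enal, via allylic alcohol 8 (not isolated)
Conditions: K2CO3, MeOH, rt; then MnO2, CH2Cl2, rt
Reagents that add atoms: none
Why: Base-catalysed transesterification frees the primary allylic alcohol and MnO2 oxidises only this allylic position, leaving the saturated ketone, the tertiary alcohol and the E-alkene untouched.

Step 5
Reactants: 10 4-methoxy-2-methylphenol
Product: 11 2-hydroxy-5-methoxy-3-methylbenzaldehyde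
Conditions: (CH2O)n, MgCl2, Et3N, MeCN, reflux
Reagents that add atoms: paraformaldehyde (formaldehyde), C=O
Why: Magnesium-phenoxide-directed ortho-formylation (Casnati–Skattebøl reaction) delivers the formyl group only to the single free position ortho to the hydroxyl group.

Step 6
Reactants: 11 2-hydroxy-5-methoxy-3-methylbenzaldehyde
Product: 13 2-(but-3-yn-1-yl)-4-methoxy-6-methylphenol, via homopropargylic alcohol 12 (not isolated)
Conditions: propargyl bromide, Zn, THF/sat. aq. NH4Cl, 0 °C to rt; then Et3SiH, TFA, CH2Cl2, 0 °C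
Reagents that add atoms: propargyl bromide, C#CCBr
Why: Zinc Barbier propargylation gives the homopropargylic benzylic alcohol, whose ortho-hydroxybenzyl cation (ortho-quinone methide) formed in TFA is reduced by Et3SiH (ionic hydrogenation), so the alkyne arm is attached without protecting the phenol and no stereocentre remains.

Step 7
Reactants: 13 2-(but-3-yn-1-yl)-4-methoxy-6-methylphenol
Product: 15 2-[(3E)-4-iodo-3-methylbut-3-en-1-yl]-4-methoxy-6-methylphenol, via alkenylalane 14 (not isolated)
Conditions: AlMe3 (3.5 equiv), Cp2ZrCl2 (25 mol %), CH2Cl2, 0 °C to rt; then I2, THF, −30 °C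
Reagents that add atoms: trimethylaluminium, C[Al](C)C; iodine, [I][I]
Why: Negishi zirconium-catalysed carboalumination adds methyl and aluminium syn across the terminal alkyne with the methyl group on the internal carbon, and iodinolysis with retention gives the E-alkenyl iodide, the phenol being masked in the flask as its aluminium phenoxide.

Step 8
Reactants: 15 2-[(3E)-4-iodo-3-methylbut-3-en-1-yl]-4-methoxy-6-methylphenol; 9 (2E)-11-hydroxy-3,7,11-trimethyl-8-oxododec-2-enal
Product: 16 (3E,6E)-5,15-dihydroxy-1-(2-hydroxy-5-methoxy-3-methylphenyl)-3,7,11,15-tetramethylhexadeca-3,6-dien-12-one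
Conditions: CrCl2 (4 equiv), NiCl2 (2 mol %), DMSO, rt
Reagents that add atoms: none
Why: Nozaki–Hiyama–Kishi coupling: the alkenylchromium reagent generated under nickel catalysis adds only to the aldehyde, tolerates the ketone and the free hydroxyl groups and keeps both alkene geometries; the new carbinol centre is uncontrolled and is removed in step 9.

Step 9
Reactants: 16 (3E,6E)-5,15-dihydroxy-1-(2-hydroxy-5-methoxy-3-methylphenyl)-3,7,11,15-tetramethylhexadeca-3,6-dien-12-one
Product: 17 (3E,6E)-15-hydroxy-1-(2-hydroxy-5-methoxy-3-methylphenyl)-3,7,11,15-tetramethylhexadeca-3,6-diene-5,12-dione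
Conditions: MnO2, CH2Cl2, 0 °C to rt; filtration through Celite, no silica
Reagents that add atoms: none
Why: MnO2 oxidation of the doubly allylic alcohol under neutral heterogeneous conditions gives the cross-conjugated (E,E)-dienone without touching the saturated ketone or the tertiary alcohol, and the crude product is kept off silica so that the phenol does not add to the enone before a chiral catalyst is present.

Step 10
Reactants: 17 (3E,6E)-15-hydroxy-1-(2-hydroxy-5-methoxy-3-methylphenyl)-3,7,11,15-tetramethylhexadeca-3,6-diene-5,12-dione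
Product: 20 (3aS,7aS)-5-(2-hydroxy-2-methylpropyl)-6-{[(2R)-6-methoxy-2,8-dimethyl-3,4-dihydro-2H-chromen-2-yl]methyl}-3a,7a-dimethyl-1,2,3,3a,7,7a-hexahydro-4H-inden-4-one (CNP0224132.1), via chroman enone 18 (not isolated), via cyclopentane diketone 19 (not isolated)
Conditions: squaramide of 9-amino-9-deoxy-epi-quinidine or -epi-quinine bearing a 3,5-bis(trifluoromethyl)phenyl group (10 mol %, pseudoenantiomer that leads to the (R)-chroman), PhMe, −20 °C; then 9-amino-9-deoxy-epi-quinidine or -epi-quinine (20 mol %, pseudoenantiomer selected for the (1S,2S)-cyclopentane of 19), 2-FC6H4CO2H (60 mol %), 50 °C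
Reagents that add atoms: none
Why: Proposed new method: a relay of two organocatalytic activation modes closes the rings in the biosynthetic order — (a) the squaramide hydrogen-bonds the dienone carbonyl while its quinuclidine deprotonates the phenol, so a 6-exo oxa-Michael addition to the Re face of the (E)-β,β-disubstituted enone arm next to the arene sets the (R)-chroman centre (closest known type: bifunctional base/hydrogen-bond-catalysed asymmetric intramolecular oxa-Michael addition of phenols to enones); (b) once the acid has switched this base off, the primary amine condenses only with the unhindered saturated ketone, and its more substituted secondary enamine adds 5-exo to the Si face of the remaining enone β-carbon through a compact aza-ene-like transition state that places the two carbonyl-bearing arms cis and creates both quaternary carbons as (S,S), the racemic α-methyl centre of 17 being funnelled through the enamine (closest known types: d'Angelo-type Michael additions of secondary enamines that form quaternary carbons, and cinchona primary amine/acid-catalysed intramolecular ketone-to-enone Michael additions); (c) the same amine, now as the less substituted enamine, attacks the 1,5-related ketone and dehydration gives the tetrasubstituted enone (Hajos–Parrish/Robinson-type aldol condensation), only the cis adduct being able to close while any trans adduct reverts by retro-Michael, and the chroman centre survives because its β-aryloxy ketone, flanked by two neopentyl carbons, is not enolised under these weakly acidic conditions.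

## Compound list

1 | geranyl acetate, (2E)-3,7-dimethylocta-2,6-dien-1-yl acetate | CC(=O)OC/C=C(\C)CCC=C(C)C | starting material
2 | (2E,6E)-8-hydroxy-3,7-dimethylocta-2,6-dien-1-yl acetate | CC(=O)OC/C=C(\C)CC/C=C(\C)CO | intermediate
3 | (2E,6E)-3,7-dimethyl-8-oxoocta-2,6-dien-1-yl acetate | CC(=O)OC/C=C(\C)CC/C=C(\C)C=O | intermediate
4 | 4-chloro-2-methylbutan-2-ol | CC(C)(O)CCCl | starting material
5 | [3-(chloromagnesiooxy)-3-methylbutyl]magnesium chloride | CC(C)(CC[Mg]Cl)O[Mg]Cl | intermediate
6 | (2E,6E)-8,11-dihydroxy-3,7,11-trimethyldodeca-2,6-dien-1-yl acetate (racemic at C8) | CC(=O)OC/C=C(\C)CC/C=C(\C)C(O)CCC(C)(C)O | intermediate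
7 | (2E)-11-hydroxy-3,7,11-trimethyl-8-oxododec-2-en-1-yl acetate (racemic at C7) | CC(=O)OC/C=C(\C)CCCC(C)C(=O)CCC(C)(C)O | intermediate
8 | (2E)-1,11-dihydroxy-3,7,11-trimethyldodec-2-en-8-one (racemic at C7) | OC/C=C(\C)CCCC(C)C(=O)CCC(C)(C)O | intermediate
9 | (2E)-11-hydroxy-3,7,11-trimethyl-8-oxododec-2-enal (racemic at C7) | O=C/C=C(\C)CCCC(C)C(=O)CCC(C)(C)O | intermediate
10 | 4-methoxy-2-methylphenol | COc1ccc(O)c(C)c1 | starting material
11 | 2-hydroxy-5-methoxy-3-methylbenzaldehyde | COc1cc(C)c(O)c(C=O)c1 | intermediate
12 | 2-(1-hydroxybut-3-yn-1-yl)-4-methoxy-6-methylphenol (racemic) | COc1cc(C)c(O)c(C(O)CC#C)c1 | intermediate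
13 | 2-(but-3-yn-1-yl)-4-methoxy-6-methylphenol | COc1cc(C)c(O)c(CCC#C)c1 | intermediate
14 | [(1E)-4-{2-[(dimethylalumanyl)oxy]-5-methoxy-3-methylphenyl}-2-methylbut-1-en-1-yl]dimethylalumane | COc1cc(C)c(O[Al](C)C)c(CC/C(C)=C/[Al](C)C)c1 | intermediate
15 | 2-[(3E)-4-iodo-3-methylbut-3-en-1-yl]-4-methoxy-6-methylphenol | COc1cc(C)c(O)c(CC/C(C)=C/I)c1 | intermediate
16 | (3E,6E)-5,15-dihydroxy-1-(2-hydroxy-5-methoxy-3-methylphenyl)-3,7,11,15-tetramethylhexadeca-3,6-dien-12-one (mixture at C5 and C11) | COc1cc(C)c(O)c(CC/C(C)=C/C(O)/C=C(\C)CCCC(C)C(=O)CCC(C)(C)O)c1 | intermediate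
17 | (3E,6E)-15-hydroxy-1-(2-hydroxy-5-methoxy-3-methylphenyl)-3,7,11,15-tetramethylhexadeca-3,6-diene-5,12-dione (racemic at C11) | COc1cc(C)c(O)c(CC/C(C)=C/C(=O)/C=C(\C)CCCC(C)C(=O)CCC(C)(C)O)c1 | intermediate
18 | (3E)-12-hydroxy-1-[(2R)-6-methoxy-2,8-dimethyl-3,4-dihydro-2H-chromen-2-yl]-4,8,12-trimethyltridec-3-ene-2,9-dione (both epimers at C8) | COc1cc(C)c2c(c1)CC[C@](C)(CC(=O)/C=C(\C)CCCC(C)C(=O)CCC(C)(C)O)O2 | intermediate
19 | 4-hydroxy-1-[(1S,2S)-2-{3-[(2R)-6-methoxy-2,8-dimethyl-3,4-dihydro-2H-chromen-2-yl]-2-oxopropyl}-1,2-dimethylcyclopentyl]-4-methylpentan-1-one | COc1cc(C)c2c(c1)CC[C@](C)(CC(=O)C[C@]3(C)CCC[C@]3(C)C(=O)CCC(C)(C)O)O2 | intermediate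
20 | (3aS,7aS)-5-(2-hydroxy-2-methylpropyl)-6-{[(2R)-6-methoxy-2,8-dimethyl-3,4-dihydro-2H-chromen-2-yl]methyl}-3a,7a-dimethyl-1,2,3,3a,7,7a-hexahydro-4H-inden-4-one | COc1cc(C)c2c(c1)CC[C@](C)(CC1=C(CC(C)(C)O)C(=O)[C@@]3(C)CCC[C@@]3(C)C1)O2 | target

## Step count and risks

Total step count: 10.
Longest linear sequence: 7 (steps 1, 2, 3, 4, 8, 9, 10); the arene arm (steps 5, 6, 7) joins at step 8.

The three steps most likely to fail:

**Step 10.** The enamine Michael addition has to join two fully substituted carbons, and the amine stage must not reopen the chroman. Fallback, setting out from 17 and coming back at 20: only the first stage of step 10 is run and chroman enone 18 is isolated. TMSOTf/Et3N (CH2Cl2, −78 to 0 °C) converts the saturated ketone into its more substituted silyl enol ether and silylates the tertiary alcohol, giving (3E)-1-[(2R)-6-methoxy-2,8-dimethyl-3,4-dihydro-2H-chromen-2-yl]-4,8,12-trimethyl-9,12-bis(trimethylsilyloxy)trideca-3,8-dien-2-one F1. An intramolecular Mukaiyama–Michael addition under a chiral silylium Lewis acid (imidodiphosphorimidate catalyst, PhMe, −40 °C) followed by dilute HCl gives diketone 19. Compound 19 is isolated and closed to 20 with pyrrolidinium acetate (PhMe, 60 °C). The nucleophile is thus preformed and the acceptor is activated by a Lewis acid, with no amine present while the quaternary carbons are made.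

**Step 3.** The alkene to be isomerised is trisubstituted and carries an α-methyl group, which slows hydride insertion. Fallback, setting out from 6 and coming back at 7: MnO2 (CH2Cl2, rt) oxidises the allylic alcohol to (2E,6E)-11-hydroxy-3,7,11-trimethyl-8-oxododeca-2,6-dien-1-yl acetate F2. Conjugate reduction of this α-methyl enone with [(Ph3P)CuH]6 (benzene, rt) then gives 7. The β,β-disubstituted alkene bearing the allylic acetate is not an acceptor and stays.

**Step 9.** The electron-rich free phenol may be oxidised by MnO2 or may add to the new dienone without a chiral catalyst. Fallback, setting out from 13 and coming back at 17: the phenol is carried as a silyl ether and released only in the flask of step 10.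
- TBSCl/imidazole (DMF) gives tert-butyl[2-(but-3-yn-1-yl)-4-methoxy-6-methylphenoxy]dimethylsilane F3.
- Carboalumination–iodination as in step 7 gives tert-butyl{2-[(3E)-4-iodo-3-methylbut-3-en-1-yl]-4-methoxy-6-methylphenoxy}dimethylsilane F4.
- Coupling with 9 (CrCl2, NiCl2 cat., DMSO) gives (3E,6E)-1-{2-[tert-butyl(dimethyl)silyl]oxy-5-methoxy-3-methylphenyl}-5,15-dihydroxy-3,7,11,15-tetramethylhexadeca-3,6-dien-12-one F5.
- MnO2 gives (3E,6E)-1-{2-[tert-butyl(dimethyl)silyl]oxy-5-methoxy-3-methylphenyl}-15-hydroxy-3,7,11,15-tetramethylhexadeca-3,6-diene-5,12-dione F6.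
- TBAF buffered with AcOH (THF, −20 °C) releases 17, which is taken at once into step 10.

Further compounds
F1 | step 10 | (3E)-1-[(2R)-6-methoxy-2,8-dimethyl-3,4-dihydro-2H-chromen-2-yl]-4,8,12-trimethyl-9,12-bis(trimethylsilyloxy)trideca-3,8-dien-2-one | COc1cc(C)c2c(c1)CC[C@](C)(CC(=O)/C=C(\C)CCCC(C)=C(O[Si](C)(C)C)CCC(C)(C)O[Si](C)(C)C)O2
F2 | step 3 | (2E,6E)-11-hydroxy-3,7,11-trimethyl-8-oxododeca-2,6-dien-1-yl acetate | CC(=O)OC/C=C(\C)CC/C=C(\C)C(=O)CCC(C)(C)O
F3 | step 9 | tert-butyl[2-(but-3-yn-1-yl)-4-methoxy-6-methylphenoxy]dimethylsilane | COc1cc(C)c(O[Si](C)(C)C(C)(C)C)c(CCC#C)c1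
F4 | step 9 | tert-butyl{2-[(3E)-4-iodo-3-methylbut-3-en-1-yl]-4-methoxy-6-methylphenoxy}dimethylsilane | COc1cc(C)c(O[Si](C)(C)C(C)(C)C)c(CC/C(C)=C/I)c1
F5 | step 9 | (3E,6E)-1-{2-[tert-butyl(dimethyl)silyl]oxy-5-methoxy-3-methylphenyl}-5,15-dihydroxy-3,7,11,15-tetramethylhexadeca-3,6-dien-12-one | COc1cc(C)c(O[Si](C)(C)C(C)(C)C)c(CC/C(C)=C/C(O)/C=C(\C)CCCC(C)C(=O)CCC(C)(C)O)c1
F6 | step 9 | (3E,6E)-1-{2-[tert-butyl(dimethyl)silyl]oxy-5-methoxy-3-methylphenyl}-15-hydroxy-3,7,11,15-tetramethylhexadeca-3,6-diene-5,12-dione | COc1cc(C)c(O[Si](C)(C)C(C)(C)C)c(CC/C(C)=C/C(=O)/C=C(\C)CCCC(C)C(=O)CCC(C)(C)O)c1
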